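**Retrosynthetic overview**
1. The 20-membered ring is opened at its two amide bonds: the acrylamide on the propyl arm is closed last by macrolactamisation, the cinnamamide on the butyl arm is made intermolecularly from N1,N4-bis-Boc-spermidine. Both Z-alkenes come from Z-selective Horner–Wadsworth–Emmons reactions of an aryl aldehyde and of a neopentyl aldehyde on the quaternary carbon.
2. The dihydrofuran (ring B) is cut at the quaternary C–aryl bond (5-exo aryl radical cyclisation, cis to the C–O bond) and at the aryl–O bond (SNAr of the ring carbinol on 3-bromo-4-fluorobenzonitrile, which brings in arene ring A).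
3. The cyclohexanone (ring C) is made first, by an inverse-demand Diels–Alder reaction of methyl coumalate with a chiral cyclic ketene acetal. This forms at once the bond from the ketone carbon to the CH2 on the side of the quaternary carbon and the bond from the other CH2 to the O-bearing CH.
4. Enabling feature: in ring C the ketone carbon is para to the quaternary carbon and 1,3 to the O-bearing ring-fusion CH. This is the imprint of a 2-pyrone-5-carboxylate/ketene acetal adduct: pyrone ring O becomes the furan O, the ester carbon becomes the vinyl carbon on the quaternary centre, the acetal carbon becomes C=O, and the lactone C=O (β to that ketone) leaves as CO2.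
5. Ring order: ring C (cycloaddition), then ring B (SNAr, radical cyclisation), then the macrolactam.

Key step: step 3

Assumption: both acrylamide double bonds are Z as written in the target SMILES, and the two diastereomeric cycloadducts of step 3 are taken to be separable on base-washed silica or by crystallisation.

**Step 1**
Reactants: 1 (1R,2R)-1,2-diphenylethane-1,2-diol; 2 2-bromo-1,1-diethoxyethane
Product: 3 (4R,5R)-2-(bromomethyl)-4,5-diphenyl-1,3-dioxolane
Conditions: TsOH·H2O (5 mol %), toluene, 110 °C, EtOH distilled off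
Reagents that add atoms: none
Why: Acid-catalysed transacetalisation driven by removal of ethanol; the two stereocentres come unchanged from the diol, and the acetal carbon is not stereogenic because the diol has a twofold axis.

**Step 2**
Reactants: 3 (4R,5R)-2-(bromomethyl)-4,5-diphenyl-1,3-dioxolane
Product: 4 (4R,5R)-2-methylidene-4,5-diphenyl-1,3-dioxolane
Conditions: KOtBu (1.3 equiv), THF, 0 to 23 °C; stored over K2CO3
Reagents that add atoms: none
Why: E2 dehydrobromination of a 2-(halomethyl)-1,3-dioxolane is the standard route to cyclic ketene acetals and touches no stereocentre.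

**Step 3**
Reactants: 4 (4R,5R)-2-methylidene-4,5-diphenyl-1,3-dioxolane; 5 methyl 2-oxo-2H-pyran-5-carboxylate (methyl coumalate)
Product: 6 methyl (1R,4R,4'R,5'R)-3-oxo-4',5'-diphenylspiro[2-oxabicyclo[2.2.2]oct-5-ene-8,2'-[1,3]dioxolane]-6-carboxylate
Conditions: 4 (1.3 equiv), CH2Cl2 (filtered through K2CO3), 0 to 23 °C, dark; separation of the two diastereomers on Et3N-deactivated silica
Reagents that add atoms: none
Why: Inverse-electron-demand Diels–Alder reaction of a 2-pyrone: the nucleophilic CH2 of the ketene acetal bonds to C-6 of methyl coumalate (β to the ester, vinylogous to the lactone carbonyl) and the acetal carbon to C-3 in an asynchronous, suprafacial [4+2] addition, the closest known cases being the additions of 1,1-dialkoxyethenes to methyl coumalate and to 3-carbomethoxy-2-pyrone. The one ring that closes is the carbocyclic six-membered ring, formed as a boat that the lactone bridge locks into a 2-oxabicyclo[2.2.2]octene. The regiochemistry needed (acetal carbon para to the ester-bearing carbon, CH2 on the O-bearing carbon) is the one that leads to 4-alkoxybenzoates when such adducts are heated and is secured by the polarisation of the pyrone. The two bridgehead stereocentres form together with their relative configuration fixed by the bridge; the O-bearing one later controls the quaternary carbon, the other is erased by decarboxylation. Their absolute configuration is addressed by the twofold-symmetric (R,R)-diphenyldioxolane, which makes the two pyrone faces diastereotopic without creating a stereocentre at the acetal carbon: only a modest facial bias is assumed because the phenyl groups are remote, so 6 is secured by separation from its diastereomer, and the (S,S)-diol is used if 6 turns out to be the minor isomer. The chemoselectivity needed, no loss of CO2 or alcohol to a 4-alkoxybenzoate, is secured by working at or below 23 °C without acid and by the cyclic ketal.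

**Step 4**
Reactants: 6 methyl (1R,4R,4'R,5'R)-3-oxo-4',5'-diphenylspiro[2-oxabicyclo[2.2.2]oct-5-ene-8,2'-[1,3]dioxolane]-6-carboxylate
Product: 7 (2R,3R,6R,9R)-9-hydroxy-8-(methoxycarbonyl)-2,3-diphenyl-1,4-dioxaspiro[4.5]dec-7-ene-6-carboxylic acid
Conditions: LiOH·H2O (1.05 equiv), THF/H2O 3:1, 0 °C; then 1 M HCl to pH 4 at 0 °C
Reagents that add atoms: lithium hydroxide, [Li+].[OH-]
Why: Saponification by acyl–oxygen cleavage: the strained bridged lactone, an ester locked in the reactive s-cis form, should hydrolyse far faster than the conjugated methyl ester, and both stereocentres are untouched.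

**Step 5**
Reactants: 7 (2R,3R,6R,9R)-9-hydroxy-8-(methoxycarbonyl)-2,3-diphenyl-1,4-dioxaspiro[4.5]dec-7-ene-6-carboxylic acid; 8 3-bromo-4-fluorobenzonitrile
Product: 9 (2R,3R,6R,9R)-9-(2-bromo-4-cyanophenoxy)-8-(methoxycarbonyl)-2,3-diphenyl-1,4-dioxaspiro[4.5]dec-7-ene-6-carboxylic acid
Conditions: NaH (2.2 equiv), DMF, 0 °C; then 8 (1.1 equiv), 0 to 23 °C; 1 M HCl to pH 4
Reagents that add atoms: none
Why: Nucleophilic aromatic substitution (SNAr) of the fluoride para to the nitrile by the secondary alkoxide keeps the carbinol C–O bond, so the configuration is retained and the former pyrone oxygen becomes the aryl ether oxygen, while the carboxylate on the neighbouring acidic CH blocks E1cB loss of the aryloxide.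

**Step 6**
Reactants: 9 (2R,3R,6R,9R)-9-(2-bromo-4-cyanophenoxy)-8-(methoxycarbonyl)-2,3-diphenyl-1,4-dioxaspiro[4.5]dec-7-ene-6-carboxylic acid
Product: 11 (2R,3R,6R,9R)-9-(2-bromo-4-formylphenoxy)-8-(hydroxymethyl)-2,3-diphenyl-1,4-dioxaspiro[4.5]dec-7-ene-6-carboxylic acid, via aldimine 10 (not isolated)
Conditions: iBu2AlH (5 equiv), CH2Cl2, −78 to −40 °C; aq. KNaC4H4O6, then 1 M HCl to pH 4
Reagents that add atoms: water, O
Why: Hydride reduction with iBu2AlH takes the conjugated ester to the allylic alcohol (1,2-reduction) and the nitrile to the N-aluminio aldimine, which is hydrolysed to the aldehyde on work-up, while the aluminium carboxylate is not reduced at low temperature and no stereocentre is affected.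

**Step 7**
Reactants: 11 (2R,3R,6R,9R)-9-(2-bromo-4-formylphenoxy)-8-(hydroxymethyl)-2,3-diphenyl-1,4-dioxaspiro[4.5]dec-7-ene-6-carboxylic acid
Product: 12 (2R,4aR,9bR,4'R,5'R)-8-formyl-9b-(hydroxymethyl)-4',5'-diphenyl-1,2,4,4a-tetrahydro-9bH-spiro[dibenzo[b,d]furan-3,2'-[1,3]dioxolane]-2-carboxylic acid
Conditions: Bu3SnH (1.5 equiv, syringe pump), AIBN (0.2 equiv), benzene (0.02 M), 80 °C; aq. KF
Reagents that add atoms: none
Why: Tin hydride-mediated 5-exo-trig aryl radical cyclisation onto the trisubstituted alkene, as in aryl radical routes to cis-hydrodibenzofurans with a benzylic quaternary carbon; the tether through the ether oxygen lets the aryl radical reach only the alkene face syn to the C–O bond, so the quaternary centre forms cis to the oxygen, and the resulting secondary radical is reduced by Bu3SnH.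

**Step 8**
Reactants: 12 (2R,4aR,9bR,4'R,5'R)-8-formyl-9b-(hydroxymethyl)-4',5'-diphenyl-1,2,4,4a-tetrahydro-9bH-spiro[dibenzo[b,d]furan-3,2'-[1,3]dioxolane]-2-carboxylic acid
Product: 14 (4aR,9bR)-9b-(hydroxymethyl)-3-oxo-1,2,3,4,4a,9b-hexahydrodibenzo[b,d]furan-8-carbaldehyde, via β-keto acid 13 (not isolated)
Conditions: 2 M HCl, 1,4-dioxane, 70 °C
Reagents that add atoms: water, O
Why: Acid hydrolysis of the ketal unmasks the ketone and the β-keto acid then decarboxylates; the quaternary centre cannot epimerise and the β-aryloxy ketone can only re-close cis, so both stereocentres are kept and the auxiliary diol is recovered.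

**Step 9**
Reactants: 14 (4aR,9bR)-9b-(hydroxymethyl)-3-oxo-1,2,3,4,4a,9b-hexahydrodibenzo[b,d]furan-8-carbaldehyde
Product: 15 ethyl (Z)-3-[(4aR,9bR)-9b-(hydroxymethyl)-3-oxo-1,2,3,4,4a,9b-hexahydrodibenzo[b,d]furan-8-yl]prop-2-enoate
Conditions: (PhO)2P(O)CH2CO2Et (1.2 equiv), NaH (1.15 equiv), THF, −78 to 0 °C
Reagents that add atoms: ethyl 2-(diphenoxyphosphoryl)acetate, CCOC(=O)CP(=O)(Oc1ccccc1)Oc1ccccc1
Why: Z-selective Horner–Wadsworth–Emmons reaction with an Ando diaryl phosphonoacetate (fast elimination from the kinetic adduct); the weakly basic phosphonate anion should react with the aryl aldehyde and not with the ketone or the free alcohol at low temperature.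

**Step 10**
Reactants: 15 ethyl (Z)-3-[(4aR,9bR)-9b-(hydroxymethyl)-3-oxo-1,2,3,4,4a,9b-hexahydrodibenzo[b,d]furan-8-yl]prop-2-enoate
Product: 16 (Z)-3-[(4aR,9bR)-9b-(hydroxymethyl)-3-oxo-1,2,3,4,4a,9b-hexahydrodibenzo[b,d]furan-8-yl]prop-2-enoic acid
Conditions: LiOH (2 equiv), THF/H2O 3:1, 0 to 23 °C; 1 M HCl to pH 3
Reagents that add atoms: lithium hydroxide, [Li+].[OH-]
Why: Ester saponification, which should leave the Z-alkene unchanged; any reversible opening of the β-aryloxy ketone re-closes cis on acidification.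

**Step 11**
Reactants: 16 (Z)-3-[(4aR,9bR)-9b-(hydroxymethyl)-3-oxo-1,2,3,4,4a,9b-hexahydrodibenzo[b,d]furan-8-yl]prop-2-enoic acid; 17 tert-butyl N-(4-aminobutyl)-N-[3-[(tert-butoxycarbonyl)amino]propyl]carbamate (N1,N4-bis-Boc-spermidine)
Product: 19 tert-butyl N-[4-[[(Z)-3-[(4aR,9bR)-9b-(hydroxymethyl)-3-oxo-1,2,3,4,4a,9b-hexahydrodibenzo[b,d]furan-8-yl]prop-2-enoyl]amino]butyl]-N-[3-[(tert-butoxycarbonyl)amino]propyl]carbamate, via benzotriazolyl ester 18 (not isolated)
Conditions: EDC·HCl (1.2 equiv), HOBt (1.2 equiv), CH2Cl2, 0 to 23 °C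
Reagents that add atoms: none
Why: Carbodiimide/HOBt amide coupling with the only free amine of 17 (the primary amine of the butyl arm), which fixes the orientation of the polyamine; the amine should outcompete the neopentyl alcohol for the active ester.

**Step 12**
Reactants: 19 tert-butyl N-[4-[[(Z)-3-[(4aR,9bR)-9b-(hydroxymethyl)-3-oxo-1,2,3,4,4a,9b-hexahydrodibenzo[b,d]furan-8-yl]prop-2-enoyl]amino]butyl]-N-[3-[(tert-butoxycarbonyl)amino]propyl]carbamate
Product: 20 tert-butyl N-[4-[[(Z)-3-[(4aR,9bS)-9b-formyl-3-oxo-1,2,3,4,4a,9b-hexahydrodibenzo[b,d]furan-8-yl]prop-2-enoyl]amino]butyl]-N-[3-[(tert-butoxycarbonyl)amino]propyl]carbamate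
Conditions: Dess–Martin periodinane (1.3 equiv), NaHCO3, CH2Cl2, 0 to 23 °C
Reagents that add atoms: none
Why: Dess–Martin oxidation of the neopentyl primary alcohol to the aldehyde, which has no α-hydrogen and so cannot epimerise.

**Step 13**
Reactants: 20 tert-butyl N-[4-[[(Z)-3-[(4aR,9bS)-9b-formyl-3-oxo-1,2,3,4,4a,9b-hexahydrodibenzo[b,d]furan-8-yl]prop-2-enoyl]amino]butyl]-N-[3-[(tert-butoxycarbonyl)amino]propyl]carbamate
Product: 21 methyl (Z)-3-[(4aR,9bS)-8-[(Z)-3-[[4-[(tert-butoxycarbonyl)[3-[(tert-butoxycarbonyl)amino]propyl]amino]butyl]amino]-3-oxoprop-1-enyl]-3-oxo-1,2,3,4-tetrahydrodibenzo[b,d]furan-9b(4aH)-yl]prop-2-enoate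
Conditions: (CF3CH2O)2P(O)CH2CO2Me (1.3 equiv), KN(SiMe3)2 (1.25 equiv), 18-crown-6 (3 equiv), THF, −78 °C
Reagents that add atoms: methyl 2-[bis(2,2,2-trifluoroethoxy)phosphoryl]acetate, COC(=O)CP(=O)(OCC(F)(F)F)OCC(F)(F)F
Why: Still–Gennari modification of the Horner–Wadsworth–Emmons reaction, which should give the Z-enoate from the hindered aldehyde under kinetic control and is too weakly basic to touch the ketone or the N–H groups.

**Step 14**
Reactants: 21 methyl (Z)-3-[(4aR,9bS)-8-[(Z)-3-[[4-[(tert-butoxycarbonyl)[3-[(tert-butoxycarbonyl)amino]propyl]amino]butyl]amino]-3-oxoprop-1-enyl]-3-oxo-1,2,3,4-tetrahydrodibenzo[b,d]furan-9b(4aH)-yl]prop-2-enoate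
Product: 22 (Z)-3-[(4aR,9bS)-8-[(Z)-3-[[4-[(tert-butoxycarbonyl)[3-[(tert-butoxycarbonyl)amino]propyl]amino]butyl]amino]-3-oxoprop-1-enyl]-3-oxo-1,2,3,4-tetrahydrodibenzo[b,d]furan-9b(4aH)-yl]prop-2-enoic acid
Conditions: LiOH (2 equiv), THF/H2O 3:1, 0 to 23 °C; 1 M HCl to pH 4
Reagents that add atoms: lithium hydroxide, [Li+].[OH-]
Why: Saponification of the unhindered methyl ester, under which the secondary amide, the carbamates and both Z-alkenes should survive.

**Step 15**
Reactants: 22 (Z)-3-[(4aR,9bS)-8-[(Z)-3-[[4-[(tert-butoxycarbonyl)[3-[(tert-butoxycarbonyl)amino]propyl]amino]butyl]amino]-3-oxoprop-1-enyl]-3-oxo-1,2,3,4-tetrahydrodibenzo[b,d]furan-9b(4aH)-yl]prop-2-enoic acid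
Product: 23 (Z)-3-[(4aR,9bS)-8-[(Z)-3-[[4-[(3-aminopropyl)amino]butyl]amino]-3-oxoprop-1-enyl]-3-oxo-1,2,3,4-tetrahydrodibenzo[b,d]furan-9b(4aH)-yl]prop-2-enoic acid (handled as its bis(trifluoroacetate))
Conditions: CF3CO2H/CH2Cl2 1:3, 0 to 23 °C; evaporation
Reagents that add atoms: none
Why: Acidolysis of both Boc carbamates (loss of isobutene and CO2) under conditions that should not isomerise the Z-alkenes or affect the ketone.

**Step 16**
Reactants: 23 (Z)-3-[(4aR,9bS)-8-[(Z)-3-[[4-[(3-aminopropyl)amino]butyl]amino]-3-oxoprop-1-enyl]-3-oxo-1,2,3,4-tetrahydrodibenzo[b,d]furan-9b(4aH)-yl]prop-2-enoic acid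
Product: 25 target CNP0159470.1, via pentafluorophenyl ester 24 (not isolated)
Conditions: C6F5OP(O)Ph2 (FDPP, 1.5 equiv), iPr2NEt (6 equiv), DMF (1 mM, slow addition of 23), 23 °C
Reagents that add atoms: none
Why: Macrolactamisation through a pentafluorophenyl active ester at high dilution; the unhindered primary amine should be acylated in preference to the secondary amine, as in the selective acylation of the terminal nitrogens of spermidine, closing the 20-membered ring.

**Compound list**
1 | (1R,2R)-1,2-diphenylethane-1,2-diol ((R,R)-hydrobenzoin) | O[C@H](c1ccccc1)[C@H](O)c1ccccc1 | starting material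
2 | 2-bromo-1,1-diethoxyethane | CCOC(CBr)OCC | starting material
3 | (4R,5R)-2-(bromomethyl)-4,5-diphenyl-1,3-dioxolane | BrCC1O[C@H](c2ccccc2)[C@@H](c2ccccc2)O1 | intermediate
4 | (4R,5R)-2-methylidene-4,5-diphenyl-1,3-dioxolane | C=C1O[C@H](c2ccccc2)[C@@H](c2ccccc2)O1 | intermediate
5 | methyl 2-oxo-2H-pyran-5-carboxylate (methyl coumalate) | COC(=O)C1=COC(=O)C=C1 | starting material
6 | bridged lactone cycloadduct, (1R,4R) core with (4'R,5'R)-diphenyldioxolane ketal | O=C1O[C@@H]2CC3(O[C@H](c4ccccc4)[C@@H](c4ccccc4)O3)[C@H]1C=C2C(=O)OC | intermediate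
7 | hydroxy acid, (2R,3R,6R,9R)-9-hydroxy-8-(methoxycarbonyl)-2,3-diphenyl-1,4-dioxaspiro[4.5]dec-7-ene-6-carboxylic acid | COC(=O)C1=C[C@@H](C(=O)O)C2(O[C@H](c3ccccc3)[C@@H](c3ccccc3)O2)C[C@H]1O | intermediate
8 | 3-bromo-4-fluorobenzonitrile | N#Cc1ccc(F)c(Br)c1 | starting material
9 | aryl ether acid, 9-(2-bromo-4-cyanophenoxy) analogue of 7 | COC(=O)C1=C[C@@H](C(=O)O)C2(O[C@H](c3ccccc3)[C@@H](c3ccccc3)O2)C[C@H]1Oc1ccc(C#N)cc1Br | intermediate
10 | aldimine, 9-[2-bromo-4-(iminomethyl)phenoxy]-8-(hydroxymethyl) acid | OCC1=C[C@@H](C(=O)O)C2(O[C@H](c3ccccc3)[C@@H](c3ccccc3)O2)C[C@H]1Oc1ccc(C=N)cc1Br | intermediate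
11 | allylic alcohol aldehyde, 9-(2-bromo-4-formylphenoxy)-8-(hydroxymethyl) acid | OCC1=C[C@@H](C(=O)O)C2(O[C@H](c3ccccc3)[C@@H](c3ccccc3)O2)C[C@H]1Oc1ccc(C=O)cc1Br | intermediate
12 | cis-fused tricyclic ketal acid, (2R,4aR,9bR) | OC[C@]12C[C@@H](C(=O)O)C3(O[C@H](c4ccccc4)[C@@H](c4ccccc4)O3)C[C@H]1Oc1ccc(C=O)cc12 | intermediate
13 | β-keto acid, (2R,4aR,9bR)-8-formyl-9b-(hydroxymethyl)-3-oxo-1,2,3,4,4a,9b-hexahydrodibenzo[b,d]furan-2-carboxylic acid | OC[C@]12C[C@@H](C(=O)O)C(=O)C[C@H]1Oc1ccc(C=O)cc12 | intermediate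
14 | (4aR,9bR)-9b-(hydroxymethyl)-3-oxo-1,2,3,4,4a,9b-hexahydrodibenzo[b,d]furan-8-carbaldehyde | OC[C@]12CCC(=O)C[C@H]1Oc1ccc(C=O)cc12 | intermediate
15 | Z-ethyl cinnamate of the (4aR,9bR) core | OC[C@]12CCC(=O)C[C@H]1Oc1ccc(/C=C\C(=O)OCC)cc12 | intermediate
16 | Z-cinnamic acid of the (4aR,9bR) core | OC[C@]12CCC(=O)C[C@H]1Oc1ccc(/C=C\C(=O)O)cc12 | intermediate
17 | tert-butyl N-(4-aminobutyl)-N-[3-[(tert-butoxycarbonyl)amino]propyl]carbamate | NCCCCN(CCCNC(=O)OC(C)(C)C)C(=O)OC(C)(C)C | starting material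
18 | 1H-benzotriazol-1-yl ester of 16 | OC[C@]12CCC(=O)C[C@H]1Oc1ccc(/C=C\C(=O)On3nnc4ccccc43)cc12 | intermediate
19 | Z-cinnamamide alcohol, N8-acyl-N1,N4-bis-Boc-spermidine, (4aR,9bR) | OC[C@]12CCC(=O)C[C@H]1Oc1ccc(/C=C\C(=O)NCCCCN(CCCNC(=O)OC(C)(C)C)C(=O)OC(C)(C)C)cc12 | intermediate
20 | Z-cinnamamide aldehyde, (4aR,9bS) | O=C[C@]12CCC(=O)C[C@H]1Oc1ccc(/C=C\C(=O)NCCCCN(CCCNC(=O)OC(C)(C)C)C(=O)OC(C)(C)C)cc12 | intermediate
21 | bis-Z methyl acrylate amide, (4aR,9bS) | COC(=O)/C=C\[C@]12CCC(=O)C[C@H]1Oc1ccc(/C=C\C(=O)NCCCCN(CCCNC(=O)OC(C)(C)C)C(=O)OC(C)(C)C)cc12 | intermediate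
22 | bis-Z acrylic acid amide, (4aR,9bS) | OC(=O)/C=C\[C@]12CCC(=O)C[C@H]1Oc1ccc(/C=C\C(=O)NCCCCN(CCCNC(=O)OC(C)(C)C)C(=O)OC(C)(C)C)cc12 | intermediate
23 | seco amino acid, (4aR,9bS) | OC(=O)/C=C\[C@]12CCC(=O)C[C@H]1Oc1ccc(/C=C\C(=O)NCCCCNCCCN)cc12 | intermediate
24 | pentafluorophenyl ester of 23 | O=C(Oc3c(F)c(F)c(F)c(F)c3F)/C=C\[C@]12CCC(=O)C[C@H]1Oc1ccc(/C=C\C(=O)NCCCCNCCCN)cc12 | intermediate
25 | CNP0159470.1, (Z,Z)-20-membered spermidine bis-lactam on the cis-fused 3-oxo-hexahydrodibenzofuran core, quaternary carbon S and O-bearing CH R | O=C1CC[C@]23/C=C\C(=O)NCCCNCCCCNC(=O)/C=C\c4ccc(c2c4)O[C@@H]3C1 | target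

**Step count**
Total: 16 steps. Longest linear sequence: 16 steps (1 to 25); 5, 8 and 17 are bought and enter at steps 3, 5 and 11.

**Steps most likely to fail**

Step 3. Cationic oligomerisation of the hindered cyclic ketene acetal may outrun the cycloaddition, or the facial bias and the separation of the diastereomers may be too poor to give pure 6. The fallback separates ring construction from stereocontrol and sets out from 5. Cycloaddition with commercial 1,1-dimethoxyethene (CH2Cl2, 23 °C) should give the racemic dimethyl ketal lactone F1. LiOH as in step 4, followed by crystallisation of the (R)-1-phenylethylammonium salt (or that of the antipodal amine, whichever gives the less soluble salt of the wanted enantiomer), should give the resolved dimethyl ketal hydroxy acid F2. Steps 5 to 7 are then repeated on this series: SNAr with 8 to the aryl ether acid F3, reduction with iBu2AlH to the allylic alcohol aldehyde F4, and radical cyclisation to the tricyclic dimethyl ketal acid F5. Mild aqueous acid hydrolysis and decarboxylation of F5 return to the route at 14.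

Step 7. The aryl radical may be quenched before cyclisation (1,5-hydrogen transfer from the O-bearing CH or direct reduction), the cyclised radical may undergo a neophyl-type aryl shift, or the tin hydride may reduce the aldehyde. The fallback replaces the radical by an organopalladium ring closure and sets out from 11. Esterification with Me3SiCHN2 gives the methyl ester F6; this blocks the decarboxylative elimination that a free carboxylate next to an allylpalladium species would undergo. A reductive Heck cyclisation (Pd(OAc)2, PPh3, HCO2Na, Et4NCl, DMF, 80 °C) should then give the cis-fused tricyclic methyl ester F7. The ester group is cis to the aryl ether, so the alkylpalladium intermediate has no syn β-hydrogen and is reduced by formate. Hot aqueous HCl, as in step 8, hydrolyses the ketal and the β-keto ester, decarboxylates, and returns to the route at 14.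

Step 16. The secondary amine may compete for the active ester (16-membered tertiary lactam), or oligomers may form. The fallback closes the ring at the secondary amine by reductive amination, so that no free secondary amine is present before the last bond is made; it sets out from 16. Coupling of 16 with 4-aminobutanal diethyl acetal (EDC·HCl, HOBt) gives the acetal amide F8. Dess–Martin oxidation gives the aldehyde F9, and the Still–Gennari reaction of step 13 gives the Z methyl ester F10. LiOH gives the acid F11, and coupling with tert-butyl N-(3-aminopropyl)carbamate gives the diamide F12. CF3CO2H/H2O removes the Boc group and the acetal to give the amino aldehyde F13. Macrocyclic reductive amination at high dilution (NaBH(OAc)3, AcOH, 1,2-dichloroethane, 1 mM) reduces the aldimine faster than it touches the ring ketone and returns to the route at 25.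

**Further compounds**
F1 | step 3 | methyl 8,8-dimethoxy-3-oxo-2-oxabicyclo[2.2.2]oct-5-ene-6-carboxylate (racemate; one enantiomer drawn) | O=C1O[C@@H]2CC(OC)(OC)[C@H]1C=C2C(=O)OC
F2 | step 3 | (1R,4R)-4-hydroxy-6,6-dimethoxy-3-(methoxycarbonyl)cyclohex-2-ene-1-carboxylic acid | COC(=O)C1=C[C@@H](C(=O)O)C(OC)(OC)C[C@H]1O
F3 | step 3 | (1R,4R)-4-(2-bromo-4-cyanophenoxy)-6,6-dimethoxy-3-(methoxycarbonyl)cyclohex-2-ene-1-carboxylic acid | COC(=O)C1=C[C@@H](C(=O)O)C(OC)(OC)C[C@H]1Oc1ccc(C#N)cc1Br
F4 | step 3 | (1R,4R)-4-(2-bromo-4-formylphenoxy)-3-(hydroxymethyl)-6,6-dimethoxycyclohex-2-ene-1-carboxylic acid | OCC1=C[C@@H](C(=O)O)C(OC)(OC)C[C@H]1Oc1ccc(C=O)cc1Br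
F5 | step 3 | (2R,4aR,9bR)-8-formyl-9b-(hydroxymethyl)-3,3-dimethoxy-1,2,3,4,4a,9b-hexahydrodibenzo[b,d]furan-2-carboxylic acid | OC[C@]12C[C@@H](C(=O)O)C(OC)(OC)C[C@H]1Oc1ccc(C=O)cc12
F6 | step 7 | methyl ester of 11 | OCC1=C[C@@H](C(=O)OC)C2(O[C@H](c3ccccc3)[C@@H](c3ccccc3)O2)C[C@H]1Oc1ccc(C=O)cc1Br
F7 | step 7 | methyl ester of 12 | OC[C@]12C[C@@H](C(=O)OC)C3(O[C@H](c4ccccc4)[C@@H](c4ccccc4)O3)C[C@H]1Oc1ccc(C=O)cc12
F8 | step 16 | (Z)-N-(4,4-diethoxybutyl)-3-[(4aR,9bR)-9b-(hydroxymethyl)-3-oxo-1,2,3,4,4a,9b-hexahydrodibenzo[b,d]furan-8-yl]prop-2-enamide | OC[C@]12CCC(=O)C[C@H]1Oc1ccc(/C=C\C(=O)NCCCC(OCC)OCC)cc12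
F9 | step 16 | (Z)-N-(4,4-diethoxybutyl)-3-[(4aR,9bS)-9b-formyl-3-oxo-1,2,3,4,4a,9b-hexahydrodibenzo[b,d]furan-8-yl]prop-2-enamide | O=C[C@]12CCC(=O)C[C@H]1Oc1ccc(/C=C\C(=O)NCCCC(OCC)OCC)cc12
F10 | step 16 | Z methyl acrylate of F9 | COC(=O)/C=C\[C@]12CCC(=O)C[C@H]1Oc1ccc(/C=C\C(=O)NCCCC(OCC)OCC)cc12
F11 | step 16 | Z acrylic acid from F10 | OC(=O)/C=C\[C@]12CCC(=O)C[C@H]1Oc1ccc(/C=C\C(=O)NCCCC(OCC)OCC)cc12
F12 | step 16 | diamide of F11 with tert-butyl N-(3-aminopropyl)carbamate | CC(C)(C)OC(=O)NCCCNC(=O)/C=C\[C@]12CCC(=O)C[C@H]1Oc1ccc(/C=C\C(=O)NCCCC(OCC)OCC)cc12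
F13 | step 16 | amino aldehyde, (Z)-N-(3-aminopropyl) acrylamide and (Z)-N-(4-oxobutyl) cinnamamide on the (4aR,9bS) core | NCCCNC(=O)/C=C\[C@]12CCC(=O)C[C@H]1Oc1ccc(/C=C\C(=O)NCCCC=O)cc12
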